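**Plan**
- Retrosynthesis: cut the C8–O ester bond (side-chain acid) and the C15–O silyl ether, then re-join C5–C10 with C2=C3 unsaturation, which turns the ten-membered ring back into a trans-fused eudesma-1,3-diene. The C15–O and C8–O bonds are then removed to reach α-santonin.
- Enabling feature: the ring C1–C10 (C14 on C10, C15 on C4, lactone O on C6, C11–C12 on C7, ester O on C8) is a decalin lacking the C5–C10 bond, and C6, C7, C11 and the fused γ-lactone are those of α-santonin.
- Forward: rings A and B and the lactone come with santonin. C8–OH is installed first, then ring A is adjusted (trans fusion, C15 oxygenation, 1,3-diene). The ten-membered ring arises by photochemical opening (not closure), C2=C3 is reduced, and the side chain is attached last.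
- Stereochemistry: C6, C7 and C11 come from santonin; C8 from enzymatic hydroxylation with retention; 5α-H from α-face hydrogenation. That trans fusion dictates the ring-trans C1=C10 and C4=C5 geometry in the conrotatory opening.

Key step: step 12

Assumption: the fungus of step 1 is taken to insert oxygen into the equatorial 8α C–H bond with retention (giving artemisin), the 11β-hydroxy regioisomer being removed by chromatography.

**Step 1**
Reactants: 1 α-santonin
Product: 2 8α-hydroxy-α-santonin (8α-hydroxy-3-oxo-11βH-eudesma-1,4-dien-12,6α-olide)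
Conditions: Absidia coerulea, growing culture, glucose–peptone medium, air, 28 °C; 1 fed in EtOH
Reagents that add atoms: dioxygen O=O
Why: Enzymatic C–H hydroxylation by the cytochrome P450 monooxygenases of santonin-metabolising fungi proceeds with retention, and the exposed equatorial 8α-H of ring B is a known site of attack, so C8 should be set as the 8α-alcohol.

**Step 2**
Reactants: 2 8α-hydroxy-α-santonin
Product: 4 8α-hydroxy-4α-methyl-3-oxo-4βH,5αH,11βH-eudesman-12,6α-olide, via 4β-methyl epimer 3 (not isolated)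
Conditions: H2 (1 atm), 10% Pd/C, EtOAc, rt; filter; then TsOH·H2O (cat.), CH2Cl2, rt
Reagents that add atoms: none
Why: Heterogeneous catalytic hydrogenation adds hydrogen to C4=C5 from the α-face, away from the angular 10β-methyl, which sets the trans ring fusion (5α-H), and acid-catalysed enolisation then epimerises the axial 4β-methyl of 3 to the equatorial 4α-methyl.

**Step 3**
Reactants: 4 8α-hydroxy-4α-methyl-3-oxo-4βH,5αH,11βH-eudesman-12,6α-olide
Product: 5 3-oxo-8α-(triethylsilyloxy)-4βH,5αH,11βH-eudesman-12,6α-olide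
Conditions: Et3SiCl, imidazole, DMF, rt
Reagents that add atoms: chlorotriethylsilane CC[Si](Cl)(CC)CC
Why: Silyl ether formation at the only hydroxyl group; triethylsilyl is chosen because it can later be removed beside a primary tert-butyldimethylsilyl ether.

**Step 4**
Reactants: 5 3-oxo-8α-(triethylsilyloxy)-4βH,5αH,11βH-eudesman-12,6α-olide
Product: 6 3β-hydroxy-8α-(triethylsilyloxy)-4βH,5αH,11βH-eudesman-12,6α-olide
Conditions: NaBH4, MeOH, 0 °C
Reagents that add atoms: none
Why: NaBH4 reduction of the trans-decalone by axial hydride delivery from the α-face should give the equatorial 3β-alcohol needed as directing group, and the lactone is not reduced at 0 °C.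

**Step 5**
Reactants: 6 3β-hydroxy-8α-(triethylsilyloxy)-4βH,5αH,11βH-eudesman-12,6α-olide
Product: 9 3β,15-dihydroxy-8α-(triethylsilyloxy)-4βH,5αH,11βH-eudesman-12,6α-olide, via diethylhydridosilyl ether 7 (not isolated), via oxasilolane 8 (not isolated)
Conditions: Et2SiH2, [Ir(cod)OMe]2 (cat.), THF, rt; then [Ir(cod)OMe]2 (cat.), 3,4,7,8-tetramethyl-1,10-phenanthroline, norbornene, THF, 100 °C; then H2O2, KHCO3, THF–MeOH, 50 °C
Reagents that add atoms: hydrogen peroxide OO (oxygen on C15 of 9); diethylsilane CC[SiH2]CC (silicon and ethyl groups of intermediates 7 and 8 only)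
Why: Hydroxyl-directed iridium-catalysed γ-C–H silylation followed by Tamao–Fleming oxidation: the hydridosilyl ether of the equatorial 3β-OH can reach, through a five-membered oxasilolane, only the primary C–H bonds of the gauche equatorial 4α-methyl (C15), as with the equatorial C4 methyl of 3β-hydroxy triterpenoids, and oxidative C–Si cleavage gives the 1,3-diol without touching a stereocentre.

**Step 6**
Reactants: 9 3β,15-dihydroxy-8α-(triethylsilyloxy)-4βH,5αH,11βH-eudesman-12,6α-olide
Product: 10 15-(tert-butyldimethylsilyloxy)-3β-hydroxy-8α-(triethylsilyloxy)-4βH,5αH,11βH-eudesman-12,6α-olide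
Conditions: tBuMe2SiCl (1.05 equiv), imidazole, CH2Cl2, 0 °C
Reagents that add atoms: tert-butyldimethylsilyl chloride CC(C)(C)[Si](C)(C)Cl
Why: Selective silylation of the primary alcohol over the hindered secondary one with one equivalent of the bulky silyl chloride.

**Step 7**
Reactants: 10 15-(tert-butyldimethylsilyloxy)-3β-hydroxy-8α-(triethylsilyloxy)-4βH,5αH,11βH-eudesman-12,6α-olide
Product: 11 15-(tert-butyldimethylsilyloxy)-3-oxo-8α-(triethylsilyloxy)-4βH,5αH,11βH-eudesman-12,6α-olide
Conditions: (nPr4N)RuO4 (cat.), N-methylmorpholine N-oxide, 4 Å MS, CH2Cl2, rt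
Reagents that add atoms: none
Why: Ley–Griffith oxidation of the secondary alcohol under neutral conditions should leave both silyl ethers in place and avoid β-elimination of the C15 silyloxy group.

**Step 8**
Reactants: 11 15-(tert-butyldimethylsilyloxy)-3-oxo-8α-(triethylsilyloxy)-4βH,5αH,11βH-eudesman-12,6α-olide
Product: 13 15-(tert-butyldimethylsilyloxy)-3-oxo-8α-(triethylsilyloxy)-4βH,5αH,11βH-eudesm-1-en-12,6α-olide, via trimethylsilyl enol ether 12 (not isolated)
Conditions: LiN(iPr)2, Me3SiCl, THF, −78 °C; then Pd(OAc)2 (1.1 equiv), MeCN, rt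
Reagents that add atoms: chlorotrimethylsilane C[Si](C)(C)Cl (atoms present in intermediate 12 only)
Why: Saegusa–Ito oxidation: kinetic deprotonation should occur at the C2 methylene and not at the hindered C4 methine or the less acidic lactone C11, and Pd(OAc)2 converts the Δ2 silyl enol ether into the Δ1 enone by β-hydride elimination of H1.

**Step 9**
Reactants: 13 15-(tert-butyldimethylsilyloxy)-3-oxo-8α-(triethylsilyloxy)-4βH,5αH,11βH-eudesm-1-en-12,6α-olide
Product: 14 15-(tert-butyldimethylsilyloxy)-8α-(triethylsilyloxy)-3-(trifluoromethylsulfonyloxy)-5αH,11βH-eudesma-1,3-dien-12,6α-olide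
Conditions: KN(SiMe3)2, THF, −78 °C; then N-(5-chloro-2-pyridyl)bis(trifluoromethanesulfonimide), −78 °C
Reagents that add atoms: N-(5-chloro-2-pyridyl)bis(trifluoromethanesulfonimide) O=S(=O)(N(c1ccc(Cl)cn1)S(=O)(=O)C(F)(F)F)C(F)(F)F
Why: Enol triflate formation: C4 is the only enolisable ketone α-position of the 1-en-3-one, so O-sulfonylation of its potassium enolate at −78 °C (cold enough to outrun β-elimination of the silyloxy group) should give the cross-conjugated dienyl triflate, the C4 stereocentre being erased on purpose.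

**Step 10**
Reactants: 14 15-(tert-butyldimethylsilyloxy)-8α-(triethylsilyloxy)-3-(trifluoromethylsulfonyloxy)-5αH,11βH-eudesma-1,3-dien-12,6α-olide
Product: 15 15-(tert-butyldimethylsilyloxy)-8α-(triethylsilyloxy)-5αH,11βH-eudesma-1,3-dien-12,6α-olide
Conditions: Pd(OAc)2 (cat.), PPh3, HCO2H, nBu3N, DMF, 60 °C
Reagents that add atoms: none
Why: Palladium-catalysed hydrogenolysis of a vinyl triflate with formate as hydride source (oxidative addition to zerovalent palladium, decarboxylation, reductive elimination) replaces the triflate by hydrogen without moving the diene.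

**Step 11**
Reactants: 15 15-(tert-butyldimethylsilyloxy)-8α-(triethylsilyloxy)-5αH,11βH-eudesma-1,3-dien-12,6α-olide
Product: 16 15-(tert-butyldimethylsilyloxy)-8α-hydroxy-5αH,11βH-eudesma-1,3-dien-12,6α-olide
Conditions: HF·pyridine, pyridine, THF, 0 °C
Reagents that add atoms: none
Why: Selective desilylation: a secondary triethylsilyl ether is cleaved by buffered HF·pyridine markedly faster than a primary tert-butyldimethylsilyl ether, and the buffered medium should spare the diene and the lactone.

**Step 12**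
Reactants: 16 15-(tert-butyldimethylsilyloxy)-8α-hydroxy-5αH,11βH-eudesma-1,3-dien-12,6α-olide
Product: 17 15-(tert-butyldimethylsilyloxy)-8α-hydroxy-11βH-germacra-1(10),2,4-trien-12,6α-olide (C1=C10 and C4=C5 ring-trans, C2=C3 cis), kept as the cold photolysate
Conditions: hν (254 nm, low-pressure Hg lamp, quartz), degassed Et2O–MeOH, −78 °C, to the photostationary state
Reagents that add atoms: none
Why: π→π* excitation of the s-cis ring A diene triggers a conrotatory 6π electrocyclic ring-opening that breaks the C5–C10 σ bond and converts it, with the two former π bonds, into the C1=C10, C2=C3 and C4=C5 π bonds. The closest known reaction type is the photochemical opening of cyclohexa-1,3-dienes to hexa-1,3,5-trienes (provitamin D to previtamin D), which with trans-fused bicyclic dienes gives cyclodeca-1,3,5-trienes. No ring is closed: the ten-membered carbocycle is released from the decalin by scission of its central bond, so no entropic or transannular cost of a cyclisation is paid. No stereocentre is created; C5 and C10 become trigonal and C6, C7, C8 and C11 are spectators. The step needs ring-trans geometry at C1=C10 and C4=C5, which the trans fusion (5α-H, 10β-CH3) secures because conrotation swings both ring B bonds (C10–C9 and C5–C6) outward and leaves C2=C3 cis. It also needs the triene to survive, which the low temperature (no thermal disrotatory re-closure), interruption at the photostationary state and direct use in step 13 should secure.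

**Step 13**
Reactants: 17 15-(tert-butyldimethylsilyloxy)-8α-hydroxy-11βH-germacra-1(10),2,4-trien-12,6α-olide
Product: 18 15-(tert-butyldimethylsilyloxy)-8α-hydroxy-11βH-germacra-1(10),4-dien-12,6α-olide (both ring double bonds ring-trans)
Conditions: KO2CN=NCO2K, AcOH, Et2O–MeOH, −40 → −20 °C, dark
Reagents that add atoms: none
Why: Diimide reduction (concerted syn transfer of two hydrogens) discriminates strongly by substitution and strain, so the cis-disubstituted, twisted C2=C3 bond should be reduced while the trisubstituted C1=C10 and C4=C5 bonds, the lactone and the silyl ether stay untouched, and any reduced residual diene 16 is removed by chromatography.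

**Step 14**
Reactants: 19 2-(bromomethyl)acrylic acid
Product: 20 2-(acetoxymethyl)acrylic acid
Conditions: KOAc, AcOH, 60 °C
Reagents that add atoms: potassium acetate [K+].CC(=O)[O-]
Why: SN2 displacement of the activated allylic bromide by acetate (the SN2′ path gives the same product because the allyl unit is symmetrical), the acetic acid medium keeping the substrate carboxyl protonated and so suppressing self-alkylation.

**Step 15**
Reactants: 18 15-(tert-butyldimethylsilyloxy)-8α-hydroxy-11βH-germacra-1(10),4-dien-12,6α-olide; 20 2-(acetoxymethyl)acrylic acid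
Product: 22 8α-[2-(acetoxymethyl)acryloyloxy]-15-(tert-butyldimethylsilyloxy)-11βH-germacra-1(10),4-dien-12,6α-olide, via acid chloride 21 (not isolated)
Conditions: 20, 1-chloro-N,N,2-trimethylprop-1-en-1-amine, CH2Cl2, 0 °C; then 18, pyridine, CH2Cl2, 0 °C → rt
Reagents that add atoms: 1-chloro-N,N,2-trimethylprop-1-en-1-amine CC(C)=C(Cl)N(C)C (chlorine of intermediate 21 only)
Why: Esterification by acylation with an acid chloride made under neutral conditions from an α-chloroenamine; pyridine is used without 4-(dimethylamino)pyridine to avoid SN2′ displacement of the allylic acetate, and the only free hydroxyl of 18 is the 8α-OH, whose configuration is not touched.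

**Step 16**
Reactants: 22 8α-[2-(acetoxymethyl)acryloyloxy]-15-(tert-butyldimethylsilyloxy)-11βH-germacra-1(10),4-dien-12,6α-olide
Product: 23 8α-[2-(acetoxymethyl)acryloyloxy]-15-hydroxy-11βH-germacra-1(10),4-dien-12,6α-olide (target)
Conditions: HF·pyridine, pyridine, THF, 0 °C → rt
Reagents that add atoms: none
Why: Fluoride cleavage of the primary allylic silyl ether with buffered HF·pyridine, which is not basic enough for acyl migration or conjugate addition to the acrylate and not acidic enough to trigger transannular cyclisation of the germacra-1(10),4-diene.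

**Compound list**
1 | α-santonin (3-oxo-6βH,7αH,11βH-eudesma-1,4-dien-12,6α-olide) | C[C@H]1[C@@H]2CC[C@]3(C=CC(=O)C(=C3[C@H]2OC1=O)C)C | starting material
2 | 8α-hydroxy-α-santonin (artemisin) | O[C@H]1C[C@@]3(C)C=CC(=O)C(C)=C3[C@H]2OC(=O)[C@@H](C)[C@H]12 | intermediate
3 | 8α-hydroxy-4β-methyl-3-oxo-4αH,5αH,11βH-eudesman-12,6α-olide (axial methyl) | O[C@H]1C[C@@]3(C)CCC(=O)[C@H](C)[C@@H]3[C@H]2OC(=O)[C@@H](C)[C@H]12 | intermediate (not isolated)
4 | 8α-hydroxy-4α-methyl-3-oxo-4βH,5αH,11βH-eudesman-12,6α-olide (trans-fused, equatorial methyl) | O[C@H]1C[C@@]3(C)CCC(=O)[C@@H](C)[C@@H]3[C@H]2OC(=O)[C@@H](C)[C@H]12 | intermediate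
5 | 3-oxo-8α-(triethylsilyloxy)-4βH,5αH,11βH-eudesman-12,6α-olide | CC[Si](CC)(CC)O[C@H]1C[C@@]3(C)CCC(=O)[C@@H](C)[C@@H]3[C@H]2OC(=O)[C@@H](C)[C@H]12 | intermediate
6 | 3β-hydroxy-8α-(triethylsilyloxy)-4βH,5αH,11βH-eudesman-12,6α-olide | CC[Si](CC)(CC)O[C@H]1C[C@@]3(C)CC[C@H](O)[C@@H](C)[C@@H]3[C@H]2OC(=O)[C@@H](C)[C@H]12 | intermediate
7 | 3β-(diethylsilyloxy)-8α-(triethylsilyloxy)-4βH,5αH,11βH-eudesman-12,6α-olide (Si–H ether) | CC[Si](CC)(CC)O[C@H]1C[C@@]3(C)CC[C@H](O[SiH](CC)CC)[C@@H](C)[C@@H]3[C@H]2OC(=O)[C@@H](C)[C@H]12 | intermediate (not isolated)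
8 | cyclic diethylsilylene bridging O3 and C15 (1-oxa-2-silacyclopentane on C3–C4) of the 8α-(triethylsilyloxy)-eudesman-12,6α-olide | CC[Si](CC)(CC)O[C@H]1C[C@@]3(C)CC[C@@H]4O[Si](CC)(CC)C[C@H]4[C@@H]3[C@H]2OC(=O)[C@@H](C)[C@H]12 | intermediate (not isolated)
9 | 3β,15-dihydroxy-8α-(triethylsilyloxy)-4βH,5αH,11βH-eudesman-12,6α-olide | CC[Si](CC)(CC)O[C@H]1C[C@@]3(C)CC[C@H](O)[C@@H](CO)[C@@H]3[C@H]2OC(=O)[C@@H](C)[C@H]12 | intermediate
10 | 15-(tert-butyldimethylsilyloxy)-3β-hydroxy-8α-(triethylsilyloxy)-4βH,5αH,11βH-eudesman-12,6α-olide | CC[Si](CC)(CC)O[C@H]1C[C@@]3(C)CC[C@H](O)[C@@H](CO[Si](C)(C)C(C)(C)C)[C@@H]3[C@H]2OC(=O)[C@@H](C)[C@H]12 | intermediate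
11 | 15-(tert-butyldimethylsilyloxy)-3-oxo-8α-(triethylsilyloxy)-4βH,5αH,11βH-eudesman-12,6α-olide | CC[Si](CC)(CC)O[C@H]1C[C@@]3(C)CCC(=O)[C@@H](CO[Si](C)(C)C(C)(C)C)[C@@H]3[C@H]2OC(=O)[C@@H](C)[C@H]12 | intermediate
12 | 15-(tert-butyldimethylsilyloxy)-8α-(triethylsilyloxy)-3-(trimethylsilyloxy)-4βH,5αH,11βH-eudesm-2-en-12,6α-olide | CC[Si](CC)(CC)O[C@H]1C[C@@]3(C)CC=C(O[Si](C)(C)C)[C@@H](CO[Si](C)(C)C(C)(C)C)[C@@H]3[C@H]2OC(=O)[C@@H](C)[C@H]12 | intermediate (not isolated)
13 | 15-(tert-butyldimethylsilyloxy)-3-oxo-8α-(triethylsilyloxy)-4βH,5αH,11βH-eudesm-1-en-12,6α-olide | CC[Si](CC)(CC)O[C@H]1C[C@@]3(C)C=CC(=O)[C@@H](CO[Si](C)(C)C(C)(C)C)[C@@H]3[C@H]2OC(=O)[C@@H](C)[C@H]12 | intermediate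
14 | 15-(tert-butyldimethylsilyloxy)-8α-(triethylsilyloxy)-3-(trifluoromethylsulfonyloxy)-5αH,11βH-eudesma-1,3-dien-12,6α-olide | CC[Si](CC)(CC)O[C@H]1C[C@@]3(C)C=CC(OS(=O)(=O)C(F)(F)F)=C(CO[Si](C)(C)C(C)(C)C)[C@@H]3[C@H]2OC(=O)[C@@H](C)[C@H]12 | intermediate
15 | 15-(tert-butyldimethylsilyloxy)-8α-(triethylsilyloxy)-5αH,11βH-eudesma-1,3-dien-12,6α-olide | CC[Si](CC)(CC)O[C@H]1C[C@@]3(C)C=CC=C(CO[Si](C)(C)C(C)(C)C)[C@@H]3[C@H]2OC(=O)[C@@H](C)[C@H]12 | intermediate
16 | 15-(tert-butyldimethylsilyloxy)-8α-hydroxy-5αH,11βH-eudesma-1,3-dien-12,6α-olide | O[C@H]1C[C@@]3(C)C=CC=C(CO[Si](C)(C)C(C)(C)C)[C@@H]3[C@H]2OC(=O)[C@@H](C)[C@H]12 | intermediate (key-step precursor)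
17 | 15-(tert-butyldimethylsilyloxy)-8α-hydroxy-11βH-germacra-1(10),2,4-trien-12,6α-olide (ring-trans C1=C10 and C4=C5, cis C2=C3) | O[C@H]1C/C(C)=C/C=C\C(CO[Si](C)(C)C(C)(C)C)=C\[C@H]2OC(=O)[C@@H](C)[C@H]12 | intermediate (key-step product)
18 | 15-(tert-butyldimethylsilyloxy)-8α-hydroxy-11βH-germacra-1(10),4-dien-12,6α-olide | O[C@H]1C/C(C)=C/CC/C(CO[Si](C)(C)C(C)(C)C)=C/[C@H]2OC(=O)[C@@H](C)[C@H]12 | intermediate
19 | 2-(bromomethyl)acrylic acid | C=C(CBr)C(=O)O | starting material
20 | 2-(acetoxymethyl)acrylic acid | C=C(COC(C)=O)C(=O)O | intermediate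
21 | 2-(acetoxymethyl)acryloyl chloride | C=C(COC(C)=O)C(Cl)=O | intermediate (not isolated)
22 | 8α-[2-(acetoxymethyl)acryloyloxy]-15-(tert-butyldimethylsilyloxy)-11βH-germacra-1(10),4-dien-12,6α-olide | C=C(COC(C)=O)C(=O)O[C@H]1C/C(C)=C/CC/C(CO[Si](C)(C)C(C)(C)C)=C/[C@H]2OC(=O)[C@@H](C)[C@H]12 | intermediate
23 | 8α-[2-(acetoxymethyl)acryloyloxy]-15-hydroxy-11βH-germacra-1(10),4-dien-12,6α-olide (CNP0291063.1) | C=C(COC(C)=O)C(=O)O[C@H]1C/C(C)=C/CC/C(CO)=C/[C@H]2OC(=O)[C@@H](C)[C@H]12 | target

**Count**
Total steps: 16. Longest linear sequence: 15 (steps 1–13, 15 and 16; step 14 prepares the side-chain acid).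

**Steps most likely to fail**

Step 12. The triene itself absorbs at 254 nm, so it may revert to the diene or drift into secondary photoproducts and the mixture may stay poor in triene; it also re-closes thermally (disrotatory) once it warms. The fallback drains the photoequilibrium physically instead of waiting for the reduction. It sets out from 16: the cold (−40 °C) solution is pumped in a closed loop through a quartz coil around the 254 nm lamp and then through a cooled, light-shielded bed of AgNO3-impregnated silica gel. The strained trans double bonds of the ten-membered ring bind monovalent silver far more strongly than the cis-diene does, so the product is held back as the AgNO3 π-complex of the triene F1 while unchanged 16 returns to the lamp. Washing the bed with cold aqueous NaCl and Et2O sets the triene free, and the route is rejoined at 17 for step 13.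

Step 5. Catalyst turnover may stall (binding of the lactone carbonyl, shielding of the silyl hydride by the ring), or silylation may stray to secondary C–H bonds. The fallback oxygenates C15 by undirected allylic oxidation of an olefin and sets out from ketone 5.
- LiBH(sBu)3 in THF at −78 °C should give the axial 3α-alcohol F2.
- POCl3 in pyridine eliminates it anti to the axial 4β-H to the 3-ene F3.
- Catalytic SeO2 with tBuOOH in CH2Cl2 oxidises the vinylic methyl group (ene reaction, then [2,3]-sigmatropic shift; the only other allylic C–H on the substituted olefin terminus is the ring-fusion methine) to the allylic alcohol F4.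
- tBuMe2SiCl and imidazole give the silyl ether F5.
- CrO3·3,5-dimethylpyrazole oxidises the allylic C2 methylene to the 3-en-2-one F6.
- KN(SiMe3)2 and N-(5-chloro-2-pyridyl)bis(trifluoromethanesulfonimide) at −78 °C deprotonate C1 and give the 2-triflyloxy-1,3-diene F7.
- Pd(OAc)2, PPh3, HCO2H and nBu3N then deliver diene 15, where the route is rejoined before step 11.

Step 9. The C4 enolate may expel the β-silyloxy group (E1cB elimination to the exocyclic enone), or the base may deprotonate the lactone at C11 before sulfonylation. The fallback forms the C3=C4 bond by dehydration instead of through an enolate. It sets out from enone 13: NaBH4 with CeCl3·7H2O in MeOH at −20 °C (Luche reduction, axial hydride) should give the 3β-allylic alcohol F8. Methyl N-(triethylammoniosulfonyl)carbamate in THF at 50 °C converts it into the sulfamate ester, which loses the cis 4β-H by syn-elimination; C10 is quaternary, so no other diene can form. This returns diene 15.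

**Further compounds**
F1 | step 12 | AgNO3 π-complex of triene 17 | O[C@H]1C/C(C)=C/C=C\C(CO[Si](C)(C)C(C)(C)C)=C\[C@H]2OC(=O)[C@@H](C)[C@H]12.[Ag+].[O-][N+](=O)[O-]
F2 | step 5 | 3α-hydroxy-8α-(triethylsilyloxy)-4βH,5αH,11βH-eudesman-12,6α-olide | CC[Si](CC)(CC)O[C@H]1C[C@@]3(C)CC[C@@H](O)[C@@H](C)[C@@H]3[C@H]2OC(=O)[C@@H](C)[C@H]12
F3 | step 5 | 8α-(triethylsilyloxy)-5αH,11βH-eudesm-3-en-12,6α-olide | CC[Si](CC)(CC)O[C@H]1C[C@@]3(C)CC=C(C)[C@@H]3[C@H]2OC(=O)[C@@H](C)[C@H]12
F4 | step 5 | 15-hydroxy-8α-(triethylsilyloxy)-5αH,11βH-eudesm-3-en-12,6α-olide | CC[Si](CC)(CC)O[C@H]1C[C@@]3(C)CC=C(CO)[C@@H]3[C@H]2OC(=O)[C@@H](C)[C@H]12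
F5 | step 5 | 15-(tert-butyldimethylsilyloxy)-8α-(triethylsilyloxy)-5αH,11βH-eudesm-3-en-12,6α-olide | CC[Si](CC)(CC)O[C@H]1C[C@@]3(C)CC=C(CO[Si](C)(C)C(C)(C)C)[C@@H]3[C@H]2OC(=O)[C@@H](C)[C@H]12
F6 | step 5 | 15-(tert-butyldimethylsilyloxy)-2-oxo-8α-(triethylsilyloxy)-5αH,11βH-eudesm-3-en-12,6α-olide | CC[Si](CC)(CC)O[C@H]1C[C@@]3(C)CC(=O)C=C(CO[Si](C)(C)C(C)(C)C)[C@@H]3[C@H]2OC(=O)[C@@H](C)[C@H]12
F7 | step 5 | 15-(tert-butyldimethylsilyloxy)-8α-(triethylsilyloxy)-2-(trifluoromethylsulfonyloxy)-5αH,11βH-eudesma-1,3-dien-12,6α-olide | CC[Si](CC)(CC)O[C@H]1C[C@@]3(C)C=C(OS(=O)(=O)C(F)(F)F)C=C(CO[Si](C)(C)C(C)(C)C)[C@@H]3[C@H]2OC(=O)[C@@H](C)[C@H]12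
F8 | step 9 | 15-(tert-butyldimethylsilyloxy)-3β-hydroxy-8α-(triethylsilyloxy)-4βH,5αH,11βH-eudesm-1-en-12,6α-olide | CC[Si](CC)(CC)O[C@H]1C[C@@]3(C)C=C[C@H](O)[C@@H](CO[Si](C)(C)C(C)(C)C)[C@@H]3[C@H]2OC(=O)[C@@H](C)[C@H]12
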